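The data are simulated with made-up constants; scatter was added.

Late in the autumn run, from 30.0 h to 40.0 h, product gains 2.9 percentage points, while the pool, meaning what has left the solid and is not yet product, stands near 14.5%. So that pool drains with a lifetime of about 49.8 h.

the same everywhere: solid substrate 0.50 M; free catalyst 0.1 mol%; second catalyst 5 mol%

| run | reagent | remark | time |
|---|---|---|---|
| autumn | 2.1 equiv | run made earlier |  |
| winter | 3.3 equiv | run made earlier |  |
| flask | 1.50 equiv |  | 30 h |

| run | time / h | product / % | solid substrate / % |
|---|---|---|---|
| autumn | 2.00 | 0.4 | 97.8 |
| autumn | 6.00 | 0.4 | 94.8 |
| autumn | 10.0 | 0.6 | 92.4 |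
| autumn | 15.0 | 2.5 | 87.3 |
| autumn | 20.0 | 3.0 | 84.3 |
| autumn | 30.0 | 7.9 | 79.1 |
| autumn | 40.0 | 10.8 | 73.3 |
| winter | 3.00 | 0.3 | 97.6 |
| winter | 4.00 | 0.1 | 96.9 |
| winter | 6.00 | 0.9 | 93.9 |
| winter | 10.0 | 1.3 | 91.5 |
| winter | 15.0 | 2.5 | 87.9 |
| winter | 25.0 | 7.0 | 81.8 |
| winter | 40.0 | 15.0 | 73.1 |

(readings scatter by 0.5 percentage points)

- as a solid, counted per litre of solution: solid substrate
- steps that have been proposed: starting material + free catalyst <-> free catalyst + intermediate; reagent + second catalyst + intermediate -> second catalyst + product; solid substrate <-> starting material
- at the start none of the solid substrate is in solution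

- amount of product at 30 h, in percent of the solid substrate charged
- the change that raises the amount of product at 30 h, in percent of the solid substrate charged most ("none" if none brings more than 2 percentage points) (birch / cedar / alder / ash / none)
- amount of product at 30 h, in percent of the solid substrate charged, after birch

- birch: doubling the dissolution coefficient of the solid substrate, all else as stated
- cedar: doubling the amount of reagent, all else as stated
- alder: doubling the solubility of the solid substrate, all else as stated
- ash: doubling the amount of free catalyst, all else as stated

The same slope in the winter run gives 21.7 h. If I scale each run inversely with reagent and average them, the flask at 1.50 equiv gets 58.7 h.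

The solid readings do not follow reagent in these two runs, since at 40.0 h the autumn run holds 73.3% and the winter run 73.1%. I therefore borrow the autumn solid curve for the flask. Up to 30 h, the area under the curve of material gone from it equals that of the whole charge off the solid for 3.38 h. Product grows roughly as the square of time, so its own share of that area is the final product times a third of the time. Product is then this area over the lifetime plus a third of the time, which gives 4.91%.

The weak link is the slope, which rests on a few readings and leaves the scaled runs apart. So I reforge it. The drain lifetime, a pseudo-first-order lifetime, is the area under the pool curve of a whole run divided by the product made, scaled to 1.50 equiv. Autumn gives 53.4 h and winter 52.5 h. Taking 52.9 h, I commit to 5.36%.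

The forecast, which I take for the other two answers, says 5.3%, names alder and gives 8.7% after birch, holding the product rate “about first order in reagent”.

The flask gives 5.70%. The best change is alder, which adds 5.5 points, and birch gives 8.96%.

    starting material + free catalyst ⇌ free catalyst + intermediate (K = 2.60, k = 291 M⁻¹ h⁻¹)
    reagent + second catalyst + intermediate → second catalyst + product (k = 2.32 M⁻² h⁻¹)
    solid substrate ⇌ starting material, rate k3*(cs3 - [starting material]) while solid is left; crystals form when [starting material] > cs3 (solubility = 0.0790 M, k = 0.0639 h⁻¹)

Read backwards, 5.70% makes the drain lifetime of the flask 49.3 h over the whole 30 h. For the same flask stopped at 8.0 h I draw the solid as a straight line through the autumn reading at 10.0 h, and the reckoning gives it 0.437%. It holds 0.314%, which makes its lifetime 74.8 h. At 30.0 h the flask holds 8.36% intermediate beside 6.78% starting material, whereas the flask stopped at 8.00 h holds 2.27% intermediate beside 4.19% starting material.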